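**Plan**
Numbering follows the nerolidol chain: C1=C2 vinyl, C3 carbinol, C6 CHBr. The oxane ring is C7 (quaternary), C8, C9, C10 (CHBr), C11 (CMe2) and O.
Retrosynthesis: the C3 silyl ether is removed first. The oxane is then cut at C7–C8 and O–C11 (with C10–Br) into a C1–C7 α-bromo methyl ketone and a homoprenyl Grignard reagent. The ketone is traced back through C7–CH3, C6–Br and C6–C7 to the C1–C6 aldehyde obtained from (S)-linalool.
Enabling feature: the ring O lies between C7, a masked ketone carbon next to the C6–Br stereocentre, and C11, the gem-dimethyl carbon vicinal to C10–Br, which is the anti/Markovnikov pattern of a bromonium opening. The C7=O can therefore serve as the two-atom partner, and a homoprenyl unit (C8 nucleophile, C11 electrophile after Br+) as the four-carbon partner, of a formal [4+2] annulation.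
Forward order: the C1–C7 chain is built linearly, the only ring arises in the fragment union, and desilylation ends the route.
Stereochemistry: C3 comes from (S)-linalool, C6 from catalyst-controlled α-bromination, C7 from C6 (polar Felkin–Anh), and C10 from C7 (chair-like anti bromoetherification).

Key step: step 8

Assumption: (S)-(+)-linalool (coriandrol) of high enantiomeric purity is taken as the commercial source of C3, and no step touches this centre.

Step 1
Reactants: 1 (S)-(+)-linalool
Product: 2 O-TBS-(S)-linalool
Conditions: TBSOTf, 2,6-lutidine, CH2Cl2, 0 °C to rt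
Reagents that add atoms: tert-butyldimethylsilyl triflate, CC(C)(C)[Si](C)(C)OS(=O)(=O)C(F)(F)F
Why: Silyl triflate/lutidine silylation is the standard way to protect a hindered tertiary allylic alcohol, and it blocks lactol formation and O3-to-C6 displacement in the later steps.

Step 2
Reactants: 2 O-TBS-(S)-linalool
Product: 4 (S)-4-[(tert-butyldimethylsilyl)oxy]-4-methylhex-5-enal, via secondary ozonide 3 (not isolated)
Conditions: O3/O2, CH2Cl2, −78 °C (Sudan Red 7B end point); then Me2S, −78 °C to rt
Reagents that add atoms: ozone, [O-][O+]=O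
Why: In this chemoselective ozonolysis the electron-rich trisubstituted C6=C7 alkene should be consumed well before the hindered vinyl group, which is inductively deactivated by the neighbouring silyloxy carbon.

Step 3
Reactants: 4 (S)-4-[(tert-butyldimethylsilyl)oxy]-4-methylhex-5-enal
Product: 6 (S)-5-[(tert-butyldimethylsilyl)oxy]-5-methylhept-6-enal, via methyl enol ether 5 (not isolated)
Conditions: MeOCH2PPh3Cl, KOtBu, THF, 0 °C; then 2 M aq HCl, THF, rt
Reagents that add atoms: (methoxymethyl)triphenylphosphonium chloride, COC[P+](c1ccccc1)(c1ccccc1)c1ccccc1.[Cl-]; water, O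
Why: Wittig methoxymethylenation followed by acid hydrolysis of the enol ether is the classical one-carbon aldehyde homologation (it adds C7), and the tertiary TBS ether should survive the brief acid treatment.

Step 4
Reactants: 6 (S)-5-[(tert-butyldimethylsilyl)oxy]-5-methylhept-6-enal
Product: 7 (2R,5S)-2-bromo-5-[(tert-butyldimethylsilyl)oxy]-5-methylhept-6-enal
Conditions: NBS (slow addition), (R)-2-{bis[3,5-bis(trifluoromethyl)phenyl][(trimethylsilyl)oxy]methyl}pyrrolidine (10 mol %), H2O (additive), 1,1,1,3,3,3-hexafluoropropan-2-ol (HFIP), 0 °C; cold short silica filtration, used at once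
Reagents that add atoms: N-bromosuccinimide, O=C1CCC(=O)N1Br
Why: In this organocatalytic asymmetric α-bromination (enamine catalysis) the diaryl(silyloxy)methyl group of the (R)-catalyst shields one face of the E-enamine, so Br+ should enter from the open face and set 6R (C2 of 7) under catalyst control, independent of the remote C3 centre.

Step 5
Reactants: 7 (2R,5S)-2-bromo-5-[(tert-butyldimethylsilyl)oxy]-5-methylhept-6-enal
Product: 9 (3R,6S)-3-bromo-6-[(tert-butyldimethylsilyl)oxy]-6-methyloct-7-en-2-ol (C2 epimers), via magnesium alkoxide 8 (not isolated)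
Conditions: MeMgBr, Et2O, −78 °C; AcOH, −78 °C
Reagents that add atoms: methylmagnesium bromide, C[Mg]Br
Why: Grignard addition to an α-bromo aldehyde at −78 °C with a cold acidic quench should outrun enolisation and epoxide closure, and the configuration of the new carbinol carbon does not matter because step 6 oxidises it.

Step 6
Reactants: 9 (3R,6S)-3-bromo-6-[(tert-butyldimethylsilyl)oxy]-6-methyloct-7-en-2-ol
Product: 10 (3R,6S)-3-bromo-6-[(tert-butyldimethylsilyl)oxy]-6-methyloct-7-en-2-one
Conditions: Dess–Martin periodinane, NaHCO3, CH2Cl2, 0 °C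
Reagents that add atoms: none
Why: The buffered Dess–Martin oxidation is non-basic and free of bromide, so it should give the α-bromo methyl ketone without enolising or exchanging the C6–Br stereocentre.

Step 7
Reactants: 11 5-bromo-2-methylpent-2-ene
Product: 12 (4-methylpent-3-en-1-yl)magnesium bromide (titrated Et2O solution)
Conditions: Mg turnings (cat. I2), Et2O, reflux
Reagents that add atoms: magnesium, [Mg]
Why: This is ordinary Grignard formation from a primary homoallylic bromide, whose cyclopropylcarbinyl equilibrium lies on the side of the open primary reagent.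

Step 8
Reactants: 10 (3R,6S)-3-bromo-6-[(tert-butyldimethylsilyl)oxy]-6-methyloct-7-en-2-one; 12 (4-methylpent-3-en-1-yl)magnesium bromide
Product: 15 O-TBS ether of the target, via magnesium alkoxide 13 (not isolated), via free bromohydrin 14 (not isolated)
Conditions: 12 (1.1 equiv), Et2O/CH2Cl2, −78 °C; then HFIP, −78 to −20 °C; then PhI(OAc)2 (1.1 equiv, one portion), −20 to 0 °C, dark
Reagents that add atoms: none
Why: Proposed new method: Grignard reagent 12 adds to the C7 carbonyl of 10 in the polar Felkin–Anh (Cornforth) sense, with C8 approaching anti to the C6–Br bond and past the C6–H, which forms C7–C8 and sets 7S from 6R; HFIP then protonates alkoxide 13 to 14, and the trivalent iodine oxidant PhI(OAc)2 converts the single equivalent of bromide that came with 12 into acetyl hypobromite, which transfers Br+ to the C10=C11 alkene. The C7 hydroxyl opens the bromonium ion at the dimethyl-substituted C11 with anti addition, a 6-endo (Markovnikov) closure that forms O–C11 and C10–Br and completes the oxane ring. The closest known reaction types are the addition of Grignard reagents to α-halo ketones, the bromoetherification of bishomoallylic tertiary alcohols with NBS in HFIP, and haloetherification with PhI(OAc)2/bromide; what is new is their merger in one flask with the counter-ion of the Grignard reagent as the bromine source, which follows from the need to leave no nucleophilic bromide beside the bromonium ion. C10 is controlled by C7 through a chair-like transition state in which anti addition places Br equatorial and the C7 methyl, not the larger C7 bromoalkyl chain, takes the axial site facing a C11 methyl, which should give the 7S,10R trans-diequatorial ring. The step needs 1,2-addition over enolisation and bromine–magnesium exchange (secured by −78 °C and the weakly coordinating Et2O/CH2Cl2 medium), attack of Br+ on C10=C11 rather than on the vinyl group (secured by the higher nucleophilicity of the trisubstituted alkene and the hindered, deactivated C1=C2), and 6-endo over 5-exo closure (secured by the tertiary C11 and the ionising, weakly nucleophilic HFIP).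

Step 9
Reactants: 15 O-TBS ether of the target
Product: 16 (3S,6R)-6-bromo-6-[(2S,5R)-5-bromo-2,6,6-trimethyloxan-2-yl]-3-methylhex-1-en-3-ol (target)
Conditions: 48% aq HF, MeCN, 0 °C to rt (polypropylene vessel)
Reagents that add atoms: none
Why: Acidic fluoride desilylation cleaves the hindered tertiary silyl ether without ever forming an alkoxide, which should avoid displacement of C6–Br by O3 and base-induced loss of the β-bromo ethers.

**Compound list**
1 | (S)-(+)-linalool, (3S)-3,7-dimethylocta-1,6-dien-3-ol | C=C[C@@](C)(O)CCC=C(C)C | starting material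
2 | O-TBS-(S)-linalool, tert-butyl{[(3S)-3,7-dimethylocta-1,6-dien-3-yl]oxy}dimethylsilane | C=C[C@@](C)(O[Si](C)(C)C(C)(C)C)CCC=C(C)C | intermediate
3 | secondary ozonide, 3,3-dimethyl-1,2,4-trioxolane carrying the (3S)-3-(TBS-oxy)-3-methylpent-4-enyl chain at C5 (epimers at C5) | C=C[C@@](C)(O[Si](C)(C)C(C)(C)C)CCC1OOC(C)(C)O1 | intermediate
4 | (S)-4-[(tert-butyldimethylsilyl)oxy]-4-methylhex-5-enal | C=C[C@@](C)(O[Si](C)(C)C(C)(C)C)CCC=O | intermediate
5 | methyl enol ether, (3S)-3-(TBS-oxy)-7-methoxy-3-methylhepta-1,6-diene (E/Z mixture) | C=C[C@@](C)(O[Si](C)(C)C(C)(C)C)CCC=COC | intermediate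
6 | (S)-5-[(tert-butyldimethylsilyl)oxy]-5-methylhept-6-enal | C=C[C@@](C)(O[Si](C)(C)C(C)(C)C)CCCC=O | intermediate
7 | (2R,5S)-2-bromo-5-[(tert-butyldimethylsilyl)oxy]-5-methylhept-6-enal | C=C[C@@](C)(O[Si](C)(C)C(C)(C)C)CC[C@@H](Br)C=O | intermediate
8 | bromomagnesium alkoxide of 9 (C2 epimers) | C=C[C@@](C)(O[Si](C)(C)C(C)(C)C)CC[C@@H](Br)C(C)O[Mg]Br | intermediate
9 | (3R,6S)-3-bromo-6-[(tert-butyldimethylsilyl)oxy]-6-methyloct-7-en-2-ol (C2 epimers) | C=C[C@@](C)(O[Si](C)(C)C(C)(C)C)CC[C@@H](Br)C(C)O | intermediate
10 | (3R,6S)-3-bromo-6-[(tert-butyldimethylsilyl)oxy]-6-methyloct-7-en-2-one | C=C[C@@](C)(O[Si](C)(C)C(C)(C)C)CC[C@@H](Br)C(C)=O | intermediate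
11 | 5-bromo-2-methylpent-2-ene (homoprenyl bromide) | CC(C)=CCCBr | starting material
12 | (4-methylpent-3-en-1-yl)magnesium bromide | CC(C)=CCC[Mg]Br | intermediate
13 | bromomagnesium alkoxide of 14 | C=C[C@@](C)(O[Si](C)(C)C(C)(C)C)CC[C@@H](Br)[C@@](C)(O[Mg]Br)CCC=C(C)C | intermediate
14 | (3S,6R,7S)-6-bromo-3-[(tert-butyldimethylsilyl)oxy]-3,7,11-trimethyldodeca-1,10-dien-7-ol | C=C[C@@](C)(O[Si](C)(C)C(C)(C)C)CC[C@@H](Br)[C@@](C)(O)CCC=C(C)C | intermediate
15 | tert-butyl({(3S,6R)-6-bromo-6-[(2S,5R)-5-bromo-2,6,6-trimethyloxan-2-yl]-3-methylhex-1-en-3-yl}oxy)dimethylsilane | C=C[C@@](C)(O[Si](C)(C)C(C)(C)C)CC[C@@H](Br)[C@]1(C)CC[C@@H](Br)C(C)(C)O1 | intermediate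
16 | (3S,6R)-6-bromo-6-[(2S,5R)-5-bromo-2,6,6-trimethyloxan-2-yl]-3-methylhex-1-en-3-ol | C=C[C@@](C)(O)CC[C@@H](Br)[C@]1(C)CC[C@@H](Br)C(C)(C)O1 | target

**Step count**
Total step count: 9.
Longest linear sequence: 8 steps (steps 1–6, 8 and 9, from 1).

**Steps most likely to fail**

Step 8 (bears the label "Proposed new method:").
- What may go wrong: enolisation or bromine–magnesium exchange during the addition, erosion of facial selectivity at C7, capture of the bromonium ion by acetate or residual bromide, competing 5-exo closure, and poor facial selectivity at C10.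
- Fallback (known chemistry, from 10 back to 15): the two bond formations are separated, and the ring is closed by oxymercuration instead of through a bromonium ion.
- From 10, the addition of 12 (Et2O/CH2Cl2, −78 °C) is quenched with AcOH, and bromohydrin 14 is isolated free of bromide salts.
- The divalent mercury salt Hg(OCOCF3)2 in MeCN at −20 °C should close the oxane reversibly and with Markovnikov regiochemistry to the C10 organomercury trifluoroacetate F1.
- Aqueous KBr exchanges the ligand to give the organomercury bromide F2.
- Br2 in pyridine at 0 °C in the dark (bromodemercuration with retention) should then give 15.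

Step 4.
- What may go wrong: racemisation of the α-bromo aldehyde through enamine or enol formation, over-bromination, and deactivation of the catalyst by N-bromination.
- Fallback (from 6 back to 10, bypassing 7, 8 and 9): catalyst control is replaced by auxiliary control with separable diastereomers.
- Pinnick oxidation (NaClO2, NaH2PO4, 2-methylbut-2-ene, tBuOH/H2O) gives (S)-5-(TBS-oxy)-5-methylhept-6-enoic acid F3.
- DCC/DMAP coupling with (R)-4-benzyloxazolidin-2-one gives the N-acyl oxazolidinone F4.
- Bu2BOTf and iPr2NEt in CH2Cl2 at −78 °C give the Z-dibutylboron enolate F5.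
- NBS at −78 °C should brominate the face away from the benzyl group to give the (2R)-α-bromo imide F6.
- MeNH(OMe)·HCl/AlMe3 gives the α-bromo N-methoxy-N-methylamide F7.
- MeMgBr in THF at −78 °C should then give 10.

Step 2.
- What may go wrong: loss of chemoselectivity between the two alkenes, that is, over-oxidation of the vinyl group.
- Fallback (from 2 back to 4): mCPBA in CH2Cl2 at 0 °C should epoxidise only the trisubstituted alkene to give the 6,7-epoxide F8. Cleavage with H5IO6 in THF/H2O at 0 °C should then give 4.

**Further compounds**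
F1 | step 8 | C10 organomercury trifluoroacetate of the O-TBS oxane (Hg equatorial, same spatial arrangement as Br in 15) | C=C[C@@](C)(O[Si](C)(C)C(C)(C)C)CC[C@@H](Br)[C@]1(C)CC[C@@H]([Hg]OC(=O)C(F)(F)F)C(C)(C)O1
F2 | step 8 | C10 organomercury bromide of the O-TBS oxane | C=C[C@@](C)(O[Si](C)(C)C(C)(C)C)CC[C@@H](Br)[C@]1(C)CC[C@@H]([Hg]Br)C(C)(C)O1
F3 | step 4 | (S)-5-[(tert-butyldimethylsilyl)oxy]-5-methylhept-6-enoic acid | C=C[C@@](C)(O[Si](C)(C)C(C)(C)C)CCCC(=O)O
F4 | step 4 | (R)-4-benzyl-3-{(S)-5-[(tert-butyldimethylsilyl)oxy]-5-methylhept-6-enoyl}oxazolidin-2-one | C=C[C@@](C)(O[Si](C)(C)C(C)(C)C)CCCC(=O)N1[C@H](Cc2ccccc2)COC1=O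
F5 | step 4 | Z-dibutylboron enolate of F4 | C=C[C@@](C)(O[Si](C)(C)C(C)(C)C)CC/C=C(\OB(CCCC)CCCC)N1[C@H](Cc2ccccc2)COC1=O
F6 | step 4 | (R)-4-benzyl-3-{(2R,5S)-2-bromo-5-[(tert-butyldimethylsilyl)oxy]-5-methylhept-6-enoyl}oxazolidin-2-one | C=C[C@@](C)(O[Si](C)(C)C(C)(C)C)CC[C@@H](Br)C(=O)N1[C@H](Cc2ccccc2)COC1=O
F7 | step 4 | (2R,5S)-2-bromo-5-[(tert-butyldimethylsilyl)oxy]-N-methoxy-N,5-dimethylhept-6-enamide | C=C[C@@](C)(O[Si](C)(C)C(C)(C)C)CC[C@@H](Br)C(=O)N(C)OC
F8 | step 2 | 6,7-epoxide of O-TBS-(S)-linalool (epimers at C6) | C=C[C@@](C)(O[Si](C)(C)C(C)(C)C)CCC1OC1(C)C
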